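Examiner: here is the alpha flask, followed so far, beside the earlier epsilon run. What is asked?

| setting | alpha | epsilon | flask |
|---|---|---|---|
| starting material | 0.20 M | 0.20 M | 0.20 M |
| second substrate | 0.10 M | 0.10 M | 0.100 M |
| capture agent | 4 mM | 4 mM | 4.00 mM |
| free catalyst | 4 mM | 2 mM | 4.0 mM |
| temperature | 80 °C | 86 °C | 80 °C |
| remark | the very flask that is asked about, followed so far | run made earlier |  |
| time |  |  | 5.0 d |

| alpha: time / d | alpha: target / % | epsilon: time / d | epsilon: target / % |
|---|---|---|---|
| 0.500 | 5.1 | 0.625 | 4.5 |
| 1.25 | 11.4 | 1.67 | 6.1 |
| 2.50 | 14.0 | 3.00 | 8.1 |
| 4.00 | 18.0 | 5.00 | 6.5 |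

(standard deviation of a reading: 1 percentage point)

- target, in percent of the starting material first charged, at 5.0 d
- which option adds most target ("none" when 2 percentage points or less is all one gets) (green / teal / violet / ochre / none)
- target present, in percent of the starting material first charged, after violet
- target present, in percent of the starting material first charged, after ochre

- green: change nothing and wait 10 d more
- teal: at 5.0 d raise the temperature by 20 K, then wait 10 d
- violet: at 5.0 d add free catalyst, 50.0 % of the amount charged, then wait 10 d
- ochre: at 5.0 d add starting material, 50.0 % of the amount charged, then wait 10 d

- in percentages every species weighs as the starting material in it: one side product counts as two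
- for target the crystals are counted in
- as a solid, counted per litre of solution: crystals
- the volume of additions can be left aside
- the numbers in the tables scatter with a standard deviation of 1 percentage point
- steps under discussion: catalyst intermediate B -> free catalyst + second product; second substrate + free catalyst <-> catalyst intermediate B; crystals <-> target; catalyst intermediate A -> free catalyst + target; starting material + target -> side product; starting material + free catalyst <-> catalyst intermediate A; catalyst intermediate A + capture agent -> trapped intermediate

Examiner: what do the readings show?

Candidate: the alpha run reads 5.1 % at 0.500 d, 14.0 % at 2.50 d and 18.0 % at 4.00 d, and the epsilon run stays between 6.1 % and 8.1 % from 1.67 d on, so target seems to level off. So I form the ceiling ratio, the concentration of target at the plateau per concentration of catalyst charged. The late alpha readings give 8.00, and the late epsilon readings give 6.90.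

Examiner: the epsilon run is hotter and has half the catalyst. Why compare them?

Candidate: in common logarithms the ratios are 0.903 and 0.839. They differ by 0.0642, less than the 0.301 by which the catalyst charges differ. So across these two runs, which differ in temperature as well, the plateau read went with the catalyst charge, within the scatter.

Examiner: dead catalyst also gives a plateau that goes with catalyst. Can these readings tell the two apart?

Candidate: no, that is the weak spot, and I take a risk here. I read the plateau as a steady state. In my reckoning target is made through catalyst intermediate A, whose level goes with starting material times free catalyst, and is lost by starting material + target. Starting material stands in both rates and cancels, leaving target concentration proportional to catalyst.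

Examiner: then commit yourself.

Candidate: at 5.0 d I say 16.0 %. Ochre leaves the ceiling where it stands, so again 16.0 %. Violet lifts it to 24.0 %, and so violet is my choice.

The forecast gives 19.8 % for now, violet as best, 50 % after violet (35 % to 65 %) and 29 % after ochre (25 % to 34 %), holding that “The yield is set by capture agent consumed, not by time.” My violet figure stands lower than its figure, and so does my ochre figure.

The flask gives 18.0 % at 5.0 d, violet as best, 24.7 % after violet and 16.6 % after ochre.

    catalyst intermediate B → free catalyst + second product (k = 0.00380 s⁻¹, Ea = 111 kJ mol⁻¹)
    second substrate + free catalyst ⇌ catalyst intermediate B (K = 6.10 M⁻¹, k = 0.00460 M⁻¹ s⁻¹, Ea = 87.0 kJ mol⁻¹, ΔH = −61.0 kJ mol⁻¹)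
    crystals ⇌ target, rate k3*(cs3 - [target]) while solid is left; crystals form when [target] > cs3 (solubility = 0.150 M, k = 0.00210 s⁻¹)
    catalyst intermediate A → free catalyst + target (k = 3.70 × 10⁻⁴ s⁻¹, Ea = 105 kJ mol⁻¹)
    starting material + target → side product (k = 4.00 × 10⁻⁵ M⁻¹ s⁻¹, Ea = 103 kJ mol⁻¹)
    starting material + free catalyst ⇌ catalyst intermediate A (K = 1.70 M⁻¹, k = 0.0770 M⁻¹ s⁻¹, Ea = 48.0 kJ mol⁻¹, ΔH = −37.0 kJ mol⁻¹)
    catalyst intermediate A + capture agent → trapped intermediate (k = 0.00150 M⁻¹ s⁻¹, Ea = 68.0 kJ mol⁻¹)
    (constants at 80 °C)

The main reason target stands where it does in this flask is the undoing of catalyst intermediate A into starting material + free catalyst: in the run with that undoing taken away, target at 5.0 d goes from 18.0 % to 67.9 %. The ceiling ratio 8.00 gave 24.0 % for violet against 24.7 %, and 16.0 % for ochre against 16.6 %. A further flask, the same but charged with 0.50 M of starting material, has the same catalyst, so the ratio puts its target at 6.40 % of that charge; it stands at 5.02 %.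

The earlier runs and the new flask were generated by integration with made-up constants, noise included.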